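The data were generated by integration on assumed constants, noise included.

In both earlier runs the left-handed substrate falls faster than the right-handed substrate , and the two new flasks, autumn and noon, differ in their charge of solid reagent.

| flask | left-handed substrate | right-handed substrate | protic impurity | solid reagent | remark | time |
|---|---|---|---|---|---|---|
| grey | 0.22 M | 0.22 M | 0.015 M | 0.165 M | run made earlier |  |
| violet | 0.30 M | 0.30 M | 0.015 M | 0.165 M | run made earlier |  |
| autumn | 0.15 M | 0.15 M | 0.0150 M | 0.165 M |  | 8.0 min |
| noon | 0.15 M | 0.15 M | 0.0150 M | 0.0500 M |  | 8.0 min |

| run | time / min | right-handed substrate / % | left-handed substrate / % | left-handed product / % |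
|---|---|---|---|---|
| grey | 0.250 | 49.1 | 49.6 | 1.4 |
| grey | 0.333 | 49.4 | 49.0 | 1.0 |
| grey | 0.500 | 48.8 | 47.5 | 1.6 |
| grey | 0.833 | 48.7 | 46.2 | 4.0 |
| grey | 1.33 | 47.4 | 42.7 | 6.7 |
| grey | 2.00 | 44.8 | 38.6 | 10.7 |
| grey | 3.00 | 42.8 | 33.2 | 16.7 |
| violet | 0.417 | 49.9 | 49.1 | 1.9 |
| violet | 0.833 | 48.2 | 47.0 | 3.1 |
| violet | 1.33 | 47.5 | 44.6 | 5.3 |
| violet | 1.50 | 47.5 | 44.2 | 6.8 |
| violet | 2.00 | 46.2 | 42.0 | 8.5 |
| violet | 2.50 | 45.4 | 39.4 | 11.2 |
| violet | 3.00 | 44.2 | 37.1 | 13.2 |

(readings scatter by 0.3 percentage points)

- partner is single-handed; left-handed substrate and right-handed substrate are mirror images of each other, charged as a racemate, each of them at the stated concentration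
- as a solid, counted per litre of solution: solid reagent
- at the start none of the solid reagent is in solution
- an excess is the difference of the two amounts in percent of their sum
- an excess is below zero if the other one leads
- the handed part of partner does not stay in what it makes, so the products of the two hands are mirror images too

* the winner by excess of right-handed substrate over left-handed substrate among what is left of the two; "neither" if no more than 2 percentage points parts them (autumn / noon / neither)
* excess of right-handed substrate over left-handed substrate among what is left of the two at the end, autumn
* excess of right-handed substrate over left-handed substrate among what is left of the two at the end, noon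

We follow one molecule of partner, which we take to be the solid reagent once dissolved, and ask which way it goes at the fork. Its preference is measured by the logarithm of the fraction of left-handed substrate left, of its own charge, over the same logarithm for the right-handed substrate. The last readings give 2.63 in grey and 2.42 in violet, and we carry their mean, the selectivity factor s = 2.53. So in a flask charged as a racemate, with the same partner meeting both hands, we take the left-handed fraction of its own charge to be the right-handed fraction raised to s at any moment of the run.

Take the main step by itself, with each dissolved molecule taken by a substrate. Autumn then loses 0.550 of the charge, which leaves 0.615 of the right-handed substrate and an excess of 35.5%. Noon loses 0.167, which leaves 0.900 and an excess of 8.01%.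

Now add the protic impurity as a third way at the fork. We guess it is as quick as an average substrate molecule, so it takes 4.76% of the partner. Autumn then loses 0.524 and noon 0.159, leaving 0.638 and 0.905 of the right-handed substrate.

Last comes the dissolving. Grey used substrate at 0.0352 M min⁻¹ on average up to 3.00 min, and at that pace autumn's charge of solid reagent passes in 4.69 min, shorter than the 8.0 min allowed. So in our reckoning the solid reagent is the limiting reagent, and time leaves the excess where it stood: 33.0% for autumn and 7.59% for noon.

The forecast says autumn, with 30% and 5.2%, on the ground that “the lag is the 0.015 M impurity eating the first reagent”. Both its numbers stand lower than ours .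

The flasks give 35.2% for autumn and 8.00% for noon, so autumn wins.

    partner + right-handed substrate → right-handed product (k = 0.100 M⁻¹ s⁻¹)
    partner + left-handed substrate → left-handed product (k = 0.260 M⁻¹ s⁻¹)
    solid reagent ⇌ partner, rate k3*(cs3 - [partner]) while solid is left; crystals form when [partner] > cs3 (solubility = 0.120 M, k = 0.00590 s⁻¹)
    partner + protic impurity → quenched reagent (k = 0.0890 M⁻¹ s⁻¹)

The gap comes from the charge of solid reagent: with that difference taken away, noon stands at 35.2% instead of 8.00%. Autumn ends with 63% of its charge of right-handed substrate, and raising that to s gives 31.3%, against the 30% of its charge of left-handed substrate that stands in autumn. The neighbour of noon with 0.085 M of solid reagent loses 0.270 by our impurity share, which leaves 0.832 of the right-handed substrate and an excess of 13.9%; that flask gives 14.7%.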